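**Retrosynthetic overview**

- Feature used: in ring A, the C4'–C5' edge (C4'–OH, C5'–O–aryl) is the carboxyl carbon and α-carbon of an aryloxyacetic acid. C3', C2', C1' and C6' are C3 to C6 of a 4-oxy-2-pyrone-5-carboxylate that carries the masked 2-oxoheptyl chain at C6.
- The target is traced back (benzyl groups, dioxolane, silyl ether) to a protected diaryl ether. Its ring A is cut at C5'–C6' and C3'–C4' into a 2-pyrone diene and an aryloxy ketene bis-silyl acetal (inverse-demand Diels-Alder reaction, then loss of CO2 and silanol).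
- The pyrone comes from a ketal-protected β-keto benzyl ester and a malonyl half-ester chloride (C-acylation, enol lactonisation, O-benzylation). The β-keto ester comes from ethyl 3-oxooctanoate.
- The ketene acetal comes from an 8-hydroxyisocoumarin and tert-butyl bromoacetate. The isocoumarin comes from an ortho-toluate and a Weinreb amide (lateral acylation, enol lactonisation, peri O-demethylation).
- Ring order: pyrone ring (step 4), isocoumarin pyranone ring on a preformed benzene ring (step 7), ring A last (step 12).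

Key step: step 12

Remark: the target has no stereocenter. Primed locants refer to ring A (C1' carboxyl-bearing, C6' chain-bearing) and pyrone locants to 2H-pyran-2-one (O1, C2 lactone carbonyl). The bridged adduct and the dihydroarene of the key step form as stereoisomer mixtures whose stereocenters vanish on aromatisation.

**Route**

Step 1
Reactants: 1 ethyl 3-oxooctanoate
Product: 2 ethyl 2-(2-pentyl-1,3-dioxolan-2-yl)acetate
Conditions: ethylene glycol, TsOH·H2O (cat.), PhMe, reflux, Dean-Stark trap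
Reagents that add atoms: ethylene glycol, OCCO
Why: Acid-catalysed ketalisation of the ketone of a β-keto ester with azeotropic removal of water is standard and masks the future side-chain carbonyl.

Step 2
Reactants: 2 ethyl 2-(2-pentyl-1,3-dioxolan-2-yl)acetate
Product: 3 2-(2-pentyl-1,3-dioxolan-2-yl)acetic acid
Conditions: LiOH·H2O, THF/MeOH/H2O, 23 °C; then cold 1 M HCl to pH 4
Reagents that add atoms: lithium hydroxide (hydroxide oxygen), [Li+].[OH-]
Why: Saponification of the unhindered ethyl ester leaves the base-stable dioxolane intact, and a cold, mildly acidic work-up should spare the ketal.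

Step 3
Reactants: 3 2-(2-pentyl-1,3-dioxolan-2-yl)acetic acid, 4 benzyl hydrogen malonate
Product: 6 benzyl 3-oxo-4-(2-pentyl-1,3-dioxolan-2-yl)butanoate, via acyl imidazolide 5 (not isolated)
Conditions: CDI, THF, 23 °C; then 4, MgCl2, Et3N, THF, 23 to 45 °C; cold 10% aq citric acid
Reagents that add atoms: none
Why: Decarboxylative Claisen condensation of an acyl imidazolide with a magnesium malonate half-ester gives the β-keto benzyl ester under near-neutral conditions that a ketal tolerates.

Step 4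
Reactants: 6 benzyl 3-oxo-4-(2-pentyl-1,3-dioxolan-2-yl)butanoate, 7 methyl 3-chloro-3-oxopropanoate
Product: 9 benzyl 4-hydroxy-2-oxo-6-[(2-pentyl-1,3-dioxolan-2-yl)methyl]-2H-pyran-5-carboxylate, via triketo diester 8 (not isolated)
Conditions: MgCl2, pyridine, CH2Cl2, 0 to 23 °C; then DBU, 23 to 40 °C; aq citric acid
Reagents that add atoms: none
Why: C-acylation of the magnesium chelate of the β-keto ester by the acid chloride, then enol lactonisation of the side-chain ketone onto the methyl ester (the only ester within reach of a six-membered ring), builds the 4-hydroxy-2-pyrone without the HCl that a direct malonyl dichloride condensation would release onto the β-keto ketal.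

Step 5
Reactants: 9 benzyl 4-hydroxy-2-oxo-6-[(2-pentyl-1,3-dioxolan-2-yl)methyl]-2H-pyran-5-carboxylate
Product: 10 benzyl 4-(benzyloxy)-2-oxo-6-[(2-pentyl-1,3-dioxolan-2-yl)methyl]-2H-pyran-5-carboxylate
Conditions: BnOH, PPh3, DIAD, THF, 0 to 23 °C
Reagents that add atoms: benzyl alcohol, OCc1ccccc1
Why: Mitsunobu alkylation of an acidic 4-hydroxy-2-pyrone (a vinylogous carboxylic acid) is known to go at O4 and not at the lactone oxygen or C3, and the neutral conditions spare the ketal.

Step 6
Reactants: 11 methyl 2,4-dimethoxy-6-methylbenzoate, 12 N-methoxy-N-methylhexanamide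
Product: 13 methyl 2,4-dimethoxy-6-(2-oxoheptyl)benzoate
Conditions: LDA (LiN(iPr)2), THF, -78 °C; then 12, -78 to -40 °C; aq NH4Cl
Reagents that add atoms: none
Why: Lateral lithiation of the ortho-toluate gives an ester-stabilised benzylic anion, and acylation by the Weinreb amide stops at the ketone because the tetrahedral chelate survives until the quench.

Step 7
Reactants: 13 methyl 2,4-dimethoxy-6-(2-oxoheptyl)benzoate
Product: 14 6,8-dimethoxy-3-pentyl-1H-isochromen-1-one
Conditions: TsOH·H2O (cat.), PhMe, reflux, 4 Å molecular sieves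
Reagents that add atoms: none
Why: Acid-catalysed enol lactonisation (6-exo-trig attack of the enol oxygen on the ortho ester, methanol removed) closes the pyranone ring to the conjugated isocoumarin.

Step 8
Reactants: 14 6,8-dimethoxy-3-pentyl-1H-isochromen-1-one
Product: 15 8-hydroxy-6-methoxy-3-pentyl-1H-isochromen-1-one
Conditions: BCl3, CH2Cl2, -78 to 0 °C; H2O
Reagents that add atoms: none
Why: BCl3 chelates between the lactone carbonyl and the peri methoxy oxygen, so only the C8 methyl ether is cleaved and the C6 methoxy group stays.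

Step 9
Reactants: 15 8-hydroxy-6-methoxy-3-pentyl-1H-isochromen-1-one, 16 tert-butyl bromoacetate
Product: 17 tert-butyl 2-[(6-methoxy-1-oxo-3-pentyl-1H-isochromen-8-yl)oxy]acetate
Conditions: Cs2CO3, DMF, 50 °C
Reagents that add atoms: none
Why: Williamson alkylation of the cesium phenoxide with a reactive α-bromo ester, the polar solvent and cesium ion breaking the hydrogen bond to the lactone carbonyl.

Step 10
Reactants: 17 tert-butyl 2-[(6-methoxy-1-oxo-3-pentyl-1H-isochromen-8-yl)oxy]acetate
Product: 18 2-[(6-methoxy-1-oxo-3-pentyl-1H-isochromen-8-yl)oxy]acetic acid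
Conditions: TFA/CH2Cl2 (1:4), 23 °C
Reagents that add atoms: none
Why: Acidolysis of the tert-butyl ester (loss of isobutene) frees the acid without touching the lactone or the aryl methyl ether.

Step 11
Reactants: 18 2-[(6-methoxy-1-oxo-3-pentyl-1H-isochromen-8-yl)oxy]acetic acid
Product: 20 8-{[2,2-bis(trimethylsilyloxy)ethenyl]oxy}-6-methoxy-3-pentyl-1H-isochromen-1-one, via trimethylsilyl ester 19 (not isolated)
Conditions: TMSCl, Et3N, THF, 0 to 23 °C; then added to LDA (LiN(iPr)2)/TMSCl, THF, -78 to 0 °C; evaporation, pentane, filtration under Ar; used crude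
Reagents that add atoms: chlorotrimethylsilane, C[Si](C)(C)Cl
Why: Silyl ester formation and then α-deprotonation with TMSCl already present traps the ester enolate on oxygen as it forms, which should outrun a Dieckmann-type attack on the peri lactone carbonyl, and two identical silyloxy groups leave no alkene isomers.

Step 12
Reactants: 10 benzyl 4-(benzyloxy)-2-oxo-6-[(2-pentyl-1,3-dioxolan-2-yl)methyl]-2H-pyran-5-carboxylate, 20 8-{[2,2-bis(trimethylsilyloxy)ethenyl]oxy}-6-methoxy-3-pentyl-1H-isochromen-1-one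
Product: 23 benzyl 6-(benzyloxy)-3-[(6-methoxy-1-oxo-3-pentyl-1H-isochromen-8-yl)oxy]-2-[(2-pentyl-1,3-dioxolan-2-yl)methyl]-4-(trimethylsilyloxy)benzoate, via bridged lactone 21 (not isolated), via dihydroarene 22 (not isolated)
Conditions: 20 (1.5 equiv), PhMe, 120 to 140 °C, sealed tube, Ar; evaporation; used crude
Reagents that add atoms: none
Why: The electron-rich alkene of 20 adds across C6 and C3 of the electron-poor pyrone diene of 10 in an inverse-electron-demand Diels-Alder reaction (probably asynchronous, the C5'–C6' bond leading), bridged lactone 21 expels CO2 by cycloreversion, and dihydroarene 22 loses trimethylsilanol (H from C5', silyloxy from C4') to give the arene. The closest known reaction type is the cycloaddition of 2-pyrone-5-carboxylates with ketene acetals, which gives 4-alkoxybenzoates after loss of CO2 and alcohol; a 4-alkoxy-6-alkyl pyrone paired with an α-aryloxy bis-silyl acetal is untried and the reaction is expected to be slow. Ring A is closed by an intermolecular [4+2] cycloaddition that forms both new ring bonds (C5'–C6' and C3'–C4'), and no stereocenter needs control because those of 21 and 22 are erased on aromatisation. The required regiochemistry is secured by the C5 ester and the lactone carbonyl, which make C6 the β- and δ-acceptor carbon and so the partner of the nucleophilic aryloxy-bearing carbon, the acetal carbon then closing onto C3. Elimination of silanol and not of aryloxide is secured because C4' of 22 carries no hydrogen, and the two identical silyloxy groups make the alkene geometry of 20 irrelevant while leaving oxygen on C4'.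

Step 13
Reactants: 23 benzyl 6-(benzyloxy)-3-[(6-methoxy-1-oxo-3-pentyl-1H-isochromen-8-yl)oxy]-2-[(2-pentyl-1,3-dioxolan-2-yl)methyl]-4-(trimethylsilyloxy)benzoate
Product: 24 benzyl 6-(benzyloxy)-4-hydroxy-3-[(6-methoxy-1-oxo-3-pentyl-1H-isochromen-8-yl)oxy]-2-(2-oxoheptyl)benzoate
Conditions: 1 M aq HCl/THF (1:3), 23 °C
Reagents that add atoms: water, O
Why: Dilute aqueous acid cleaves the aryl silyl ether at once and the dialkyl ketal more slowly, while benzyl ester, benzyl ether, diaryl ether and isocoumarin are stable, and doing this before debenzylation keeps the ketone away from a free ortho carboxylic acid under acid.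

Step 14
Reactants: 24 benzyl 6-(benzyloxy)-4-hydroxy-3-[(6-methoxy-1-oxo-3-pentyl-1H-isochromen-8-yl)oxy]-2-(2-oxoheptyl)benzoate
Product: 25 4,6-dihydroxy-3-[(6-methoxy-1-oxo-3-pentyl-1H-isochromen-8-yl)oxy]-2-(2-oxoheptyl)benzoic acid (beta-collatolic acid)
Conditions: H2 (1 atm), 10% Pd/C, EtOAc, 23 °C, stopped when two equivalents of H2 are taken up
Reagents that add atoms: none
Why: Hydrogenolysis of a benzyl ester and an aryl benzyl ether is much faster than reduction of the trisubstituted enol-lactone alkene of the isocoumarin or of the ketone, and neutral conditions at room temperature avoid decarboxylation of the 2,4-dihydroxybenzoic acid.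

**Compound list**

1 | ethyl 3-oxooctanoate | CCCCCC(=O)CC(=O)OCC | starting material
2 | ethyl 2-(2-pentyl-1,3-dioxolan-2-yl)acetate | CCCCCC1(CC(=O)OCC)OCCO1 | intermediate
3 | 2-(2-pentyl-1,3-dioxolan-2-yl)acetic acid | CCCCCC1(CC(=O)O)OCCO1 | intermediate
4 | benzyl hydrogen malonate | O=C(O)CC(=O)OCc1ccccc1 | starting material
5 | 1-(1H-imidazol-1-yl)-2-(2-pentyl-1,3-dioxolan-2-yl)ethan-1-one | CCCCCC1(CC(=O)n2ccnc2)OCCO1 | intermediate (not isolated)
6 | benzyl 3-oxo-4-(2-pentyl-1,3-dioxolan-2-yl)butanoate | CCCCCC1(CC(=O)CC(=O)OCc2ccccc2)OCCO1 | intermediate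
7 | methyl 3-chloro-3-oxopropanoate | COC(=O)CC(=O)Cl | starting material
8 | 1-benzyl 5-methyl 3-oxo-2-[2-(2-pentyl-1,3-dioxolan-2-yl)acetyl]pentanedioate | CCCCCC1(CC(=O)C(C(=O)OCc2ccccc2)C(=O)CC(=O)OC)OCCO1 | intermediate (not isolated)
9 | benzyl 4-hydroxy-2-oxo-6-[(2-pentyl-1,3-dioxolan-2-yl)methyl]-2H-pyran-5-carboxylate | O=C1C=C(O)C(C(=O)OCc2ccccc2)=C(CC2(CCCCC)OCCO2)O1 | intermediate
10 | benzyl 4-(benzyloxy)-2-oxo-6-[(2-pentyl-1,3-dioxolan-2-yl)methyl]-2H-pyran-5-carboxylate | O=C1C=C(OCc2ccccc2)C(C(=O)OCc2ccccc2)=C(CC2(CCCCC)OCCO2)O1 | intermediate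
11 | methyl 2,4-dimethoxy-6-methylbenzoate | COC(=O)c1c(C)cc(OC)cc1OC | starting material
12 | N-methoxy-N-methylhexanamide | CCCCCC(=O)N(C)OC | starting material
13 | methyl 2,4-dimethoxy-6-(2-oxoheptyl)benzoate | CCCCCC(=O)Cc1cc(OC)cc(OC)c1C(=O)OC | intermediate
14 | 6,8-dimethoxy-3-pentyl-1H-isochromen-1-one | CCCCCc1cc2cc(OC)cc(OC)c2c(=O)o1 | intermediate
15 | 8-hydroxy-6-methoxy-3-pentyl-1H-isochromen-1-one | CCCCCc1cc2cc(OC)cc(O)c2c(=O)o1 | intermediate
16 | tert-butyl bromoacetate | CC(C)(C)OC(=O)CBr | starting material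
17 | tert-butyl 2-[(6-methoxy-1-oxo-3-pentyl-1H-isochromen-8-yl)oxy]acetate | CCCCCc1cc2cc(OC)cc(OCC(=O)OC(C)(C)C)c2c(=O)o1 | intermediate
18 | 2-[(6-methoxy-1-oxo-3-pentyl-1H-isochromen-8-yl)oxy]acetic acid | CCCCCc1cc2cc(OC)cc(OCC(=O)O)c2c(=O)o1 | intermediate
19 | trimethylsilyl 2-[(6-methoxy-1-oxo-3-pentyl-1H-isochromen-8-yl)oxy]acetate | CCCCCc1cc2cc(OC)cc(OCC(=O)O[Si](C)(C)C)c2c(=O)o1 | intermediate (not isolated)
20 | 8-{[2,2-bis(trimethylsilyloxy)ethenyl]oxy}-6-methoxy-3-pentyl-1H-isochromen-1-one | C[Si](C)(C)OC(O[Si](C)(C)C)=COc1cc(OC)cc2cc(CCCCC)oc(=O)c12 | intermediate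
21 | benzyl 5-(benzyloxy)-7-[(6-methoxy-1-oxo-3-pentyl-1H-isochromen-8-yl)oxy]-3-oxo-1-[(2-pentyl-1,3-dioxolan-2-yl)methyl]-8,8-bis(trimethylsilyloxy)-2-oxabicyclo[2.2.2]oct-5-ene-6-carboxylate (stereoisomer mixture) | O=C1OC2(CC3(CCCCC)OCCO3)C(C(=O)OCc3ccccc3)=C(OCc3ccccc3)C1C(O[Si](C)(C)C)(O[Si](C)(C)C)C2Oc1cc(OC)cc2cc(CCCCC)oc(=O)c12 | intermediate (not isolated)
22 | benzyl 6-(benzyloxy)-3-[(6-methoxy-1-oxo-3-pentyl-1H-isochromen-8-yl)oxy]-2-[(2-pentyl-1,3-dioxolan-2-yl)methyl]-4,4-bis(trimethylsilyloxy)cyclohexa-1,5-diene-1-carboxylate (racemic) | CCCCCC1(CC2=C(C(=O)OCc3ccccc3)C(OCc3ccccc3)=CC(O[Si](C)(C)C)(O[Si](C)(C)C)C2Oc2cc(OC)cc3cc(CCCCC)oc(=O)c23)OCCO1 | intermediate (not isolated)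
23 | benzyl 6-(benzyloxy)-3-[(6-methoxy-1-oxo-3-pentyl-1H-isochromen-8-yl)oxy]-2-[(2-pentyl-1,3-dioxolan-2-yl)methyl]-4-(trimethylsilyloxy)benzoate | CCCCCC1(Cc2c(Oc3cc(OC)cc4cc(CCCCC)oc(=O)c34)c(O[Si](C)(C)C)cc(OCc3ccccc3)c2C(=O)OCc2ccccc2)OCCO1 | intermediate
24 | benzyl 6-(benzyloxy)-4-hydroxy-3-[(6-methoxy-1-oxo-3-pentyl-1H-isochromen-8-yl)oxy]-2-(2-oxoheptyl)benzoate | CCCCCC(=O)Cc1c(Oc2cc(OC)cc3cc(CCCCC)oc(=O)c23)c(O)cc(OCc2ccccc2)c1C(=O)OCc1ccccc1 | intermediate
25 | 4,6-dihydroxy-3-[(6-methoxy-1-oxo-3-pentyl-1H-isochromen-8-yl)oxy]-2-(2-oxoheptyl)benzoic acid (beta-collatolic acid) | CCCCCC(=O)Cc1c(Oc2cc(OC)cc3cc(CCCCC)oc(=O)c23)c(O)cc(O)c1C(=O)O | target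

**Step count and risks**

Total step count: 14. Longest linear sequence: 9 steps (steps 6 to 14, from 11).

Steps most likely to fail:

1. Step 12. The cycloaddition may be too slow, because the C4 benzyloxy group and the C6 branch both hinder bond formation at C6. Protodesilylation of 20 by the liberated silanol, or conjugate addition at C6 followed by silyl transfer without closure at C3, could then take over. Fallback: make the diaryl ether by Ullmann coupling on a ring A built from an orsellinate. It sets out from phenol 15 and amide 12 and comes back at target 25. Commercial 2,4-dihydroxy-6-methylbenzoic acid is perbenzylated (BnBr, K2CO3, DMF) to benzyl 2,4-bis(benzyloxy)-6-methylbenzoate F1. Lateral lithiation (LiN(iPr)2, THF, -78 °C) and acylation with 12 give benzyl 2,4-bis(benzyloxy)-6-(2-oxoheptyl)benzoate F2. Ketalisation with 1,2-bis(trimethylsilyloxy)ethane and catalytic TMSOTf at low temperature gives benzyl 2,4-bis(benzyloxy)-6-[(2-pentyl-1,3-dioxolan-2-yl)methyl]benzoate F3. NBS in MeCN should brominate the position ortho to the side chain and para to the C2 benzyloxy group, giving benzyl 4,6-bis(benzyloxy)-3-bromo-2-[(2-pentyl-1,3-dioxolan-2-yl)methyl]benzoate F4. Coupling of F4 with 15 (CuI, picolinic acid, K3PO4, DMSO, 100 °C) gives benzyl 4,6-bis(benzyloxy)-3-[(6-methoxy-1-oxo-3-pentyl-1H-isochromen-8-yl)oxy]-2-[(2-pentyl-1,3-dioxolan-2-yl)methyl]benzoate F5. Aqueous HCl in THF gives benzyl 4,6-bis(benzyloxy)-3-[(6-methoxy-1-oxo-3-pentyl-1H-isochromen-8-yl)oxy]-2-(2-oxoheptyl)benzoate F6, and hydrogenolysis as in step 14 gives 25.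

2. Step 11. The lithium enolate may close onto the lactone carbonyl peri to it before it is silylated, or the bis-silyl acetal may be lost by hydrolysis while the salts are removed. Fallback: keep the pyrone cycloaddition but use a dienophile without the lactone, and attach the isocoumarin afterwards. It sets out from pyrone 10 and phenol 15 and comes back at target 25. Pyrone 10 is heated with 1,1-bis(trimethylsilyloxy)ethene, the distillable ketene acetal of acetic acid. Loss of CO2 and silanol and a mild acidic work-up should give benzyl 6-(benzyloxy)-4-hydroxy-2-[(2-pentyl-1,3-dioxolan-2-yl)methyl]benzoate F7. Benzylation (BnBr, K2CO3, DMF) gives benzyl 2,4-bis(benzyloxy)-6-[(2-pentyl-1,3-dioxolan-2-yl)methyl]benzoate F3. This is carried through bromide F4, Ullmann coupling with 15 to F5, and ketone F6 to 25, as described under the first fallback.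

3. Step 4. The pyrone may be eroded by O-acylation, by self-condensation of 7 through its ketene, by retro-Claisen loss of an acyl arm from 8, or by base-induced opening of the dioxolane β to the carbonyl. Fallback: close the pyrone ring before the side chain exists. It sets out from amide 12 and comes back at pyrone 10. Benzyl acetoacetate and malonyl dichloride (CH2Cl2, 23 °C, no acid-labile group present) give benzyl 4-hydroxy-6-methyl-2-oxo-2H-pyran-5-carboxylate F8. Mitsunobu benzylation as in step 5 gives benzyl 4-(benzyloxy)-6-methyl-2-oxo-2H-pyran-5-carboxylate F9. Vinylogous deprotonation of the C6 methyl group (LiN(SiMe3)2, THF, -78 °C) and acylation with 12 give benzyl 4-(benzyloxy)-2-oxo-6-(2-oxoheptyl)-2H-pyran-5-carboxylate F10. Ketalisation with 1,2-bis(trimethylsilyloxy)ethane and catalytic TMSOTf at low temperature gives 10.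

**Further compounds**

F1 | step 12 | benzyl 2,4-bis(benzyloxy)-6-methylbenzoate | Cc1cc(OCc2ccccc2)cc(OCc2ccccc2)c1C(=O)OCc1ccccc1
F2 | step 12 | benzyl 2,4-bis(benzyloxy)-6-(2-oxoheptyl)benzoate | CCCCCC(=O)Cc1cc(OCc2ccccc2)cc(OCc2ccccc2)c1C(=O)OCc1ccccc1
F3 | step 12 | benzyl 2,4-bis(benzyloxy)-6-[(2-pentyl-1,3-dioxolan-2-yl)methyl]benzoate | CCCCCC1(Cc2cc(OCc3ccccc3)cc(OCc3ccccc3)c2C(=O)OCc2ccccc2)OCCO1
F4 | step 12 | benzyl 4,6-bis(benzyloxy)-3-bromo-2-[(2-pentyl-1,3-dioxolan-2-yl)methyl]benzoate | CCCCCC1(Cc2c(Br)c(OCc3ccccc3)cc(OCc3ccccc3)c2C(=O)OCc2ccccc2)OCCO1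
F5 | step 12 | benzyl 4,6-bis(benzyloxy)-3-[(6-methoxy-1-oxo-3-pentyl-1H-isochromen-8-yl)oxy]-2-[(2-pentyl-1,3-dioxolan-2-yl)methyl]benzoate | CCCCCC1(Cc2c(Oc3cc(OC)cc4cc(CCCCC)oc(=O)c34)c(OCc3ccccc3)cc(OCc3ccccc3)c2C(=O)OCc2ccccc2)OCCO1
F6 | step 12 | benzyl 4,6-bis(benzyloxy)-3-[(6-methoxy-1-oxo-3-pentyl-1H-isochromen-8-yl)oxy]-2-(2-oxoheptyl)benzoate | CCCCCC(=O)Cc1c(Oc2cc(OC)cc3cc(CCCCC)oc(=O)c23)c(OCc2ccccc2)cc(OCc2ccccc2)c1C(=O)OCc1ccccc1
F7 | step 11 | benzyl 6-(benzyloxy)-4-hydroxy-2-[(2-pentyl-1,3-dioxolan-2-yl)methyl]benzoate | CCCCCC1(Cc2cc(O)cc(OCc3ccccc3)c2C(=O)OCc2ccccc2)OCCO1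
F8 | step 4 | benzyl 4-hydroxy-6-methyl-2-oxo-2H-pyran-5-carboxylate | Cc1oc(=O)cc(O)c1C(=O)OCc1ccccc1
F9 | step 4 | benzyl 4-(benzyloxy)-6-methyl-2-oxo-2H-pyran-5-carboxylate | Cc1oc(=O)cc(OCc2ccccc2)c1C(=O)OCc1ccccc1
F10 | step 4 | benzyl 4-(benzyloxy)-2-oxo-6-(2-oxoheptyl)-2H-pyran-5-carboxylate | CCCCCC(=O)Cc1oc(=O)cc(OCc2ccccc2)c1C(=O)OCc1ccccc1
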